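A percent of starting material was an awkward unit for this flask, so I counted its loss X as the natural logarithm of charge over remainder. Counting just starting material + partner -> target, taken as first order in each, X integrates in closed form to a constant times partner equivalents times time times f, the time-mean share of the partner charge still present.

the same everywhere: starting material 0.010 M

| flask | partner | second substrate | third substrate | remark | time |
|---|---|---|---|---|---|
| ash | 0.90 equiv | 0.20 equiv | 5 equiv | run made earlier |  |
| elm | 3.6 equiv | 0.20 equiv | 5 equiv | run made earlier |  |
| oak | 1.8 equiv | 0.20 equiv | 7.5 equiv | run made earlier |  |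
| flask | 1.80 equiv | 0.200 equiv | 5.00 equiv |  | 5.0 h |

| run | time / h | starting material / % | target / % |
|---|---|---|---|
| ash | 0.417 | 95.2 | 4.7 |
| ash | 0.833 | 94.4 | 6.8 |
| ash | 1.33 | 87.2 | 11.3 |
| ash | 2.50 | 81.1 | 20.5 |
| ash | 5.00 | 70.5 | 26.5 |
| elm | 1.00 | 66.8 | 32.2 |
| elm | 2.00 | 45.9 | 52.9 |
| elm | 3.00 | 32.2 | 64.2 |
| elm | 4.00 | 25.9 | 71.5 |
| elm | 5.00 | 17.5 | 76.6 |
| oak | 0.417 | 90.0 | 8.5 |
| oak | 0.833 | 82.1 | 12.4 |
| oak | 1.33 | 77.5 | 22.4 |
| oak | 2.50 | 64.5 | 33.3 |
| oak | 5.00 | 47.7 | 48.6 |

(scatter of a reading: 1 percentage point)

- percent here means starting material units held: one side product counts as two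
- what is said of target includes idle adduct
- reactions considered so far: starting material + partner -> target; second substrate + partner -> second product; starting material + target -> side product; third substrate + partner -> third product; third substrate + target <-> idle adduct

1. amount of starting material in percent of the starting material charged, at 1.0 h, 2.5 h and 5.0 h

Which numbers had to be known well? Starting concentration and second substrate stood alike in ash, elm, oak and the flask, so the readings already carried them. Partner did not: from ash to elm its charge rose 4.00-fold and the final X rose 4.99-fold. I reckoned that an error of 10% in the partner charge moved the final starting material by 4.1 percentage points. Oak, with 50.0% more third substrate, stood 1.9 points above the ash-elm midpoint (the geometric mean of their final X), a smaller shift than that one.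

Then I needed the constant. The first elm hour gave 0.112 h⁻¹, the loss X per hour per equivalent of partner charged, a reading with its scatter and a pseudo-first-order constant once multiplied by the equivalents. Taking f as one at 1.0 h, I reckoned 81.7%. At 2.5 h I took oak's 64.5%, and at 5.0 h I took 46.8%, halfway between midpoint and oak.

The forecast gave 81%, 64% and 46%, judging that “the third substrate has a small effect”. The flask gave 81.8%, 64.1% and 46.7%.

    starting material + partner → target (k = 0.00350 L mol⁻¹ s⁻¹)
    second substrate + partner → second product (k = 0.0180 L mol⁻¹ s⁻¹)
    starting material + target → side product (k = 7.80 × 10⁻⁴ L mol⁻¹ s⁻¹)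
    third substrate + partner → third product (k = 2.70 × 10⁻⁴ L mol⁻¹ s⁻¹)
    third substrate + target ⇌ idle adduct, settled at all times (K = 12.0 L mol⁻¹)

Counted against that first-hour constant of 0.112 h⁻¹, the flask's final amount gives f = 0.755, and elm's final reading gives a higher 0.864. In the flask, the half-life of starting material by its own step lengthened from 4.3 h at 1.59 h to 6.7 h at 5.00 h, when partner stood at 45.5% of its charge and that step was using it 1.3 times as fast as third substrate + partner -> third product.

(The data are simulated for an exercise; scatter was added.)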